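**Plan** (indane numbering: C1 = benzylidene carbon, C2 = CH with the 3,5-dihydroxyphenyl ring, C3 = CH with the 4-hydroxy-3-methoxyphenyl ring, C3a/C7a = ring fusion)
1. Retrosynthesis: the five benzyl ethers come off last; then the C2–C3 bond is cut, which opens the only non-aromatic ring and clears both stereocentres and the exocyclic olefin at once, leaving an acyclic p-hydroxybenzhydrol (C3) with an ortho (E)-α-benzylstilbene (C1=C2).
2. Further cuts: the carbinol C3–aryl bond (aryllithium + aldehyde), the C7a–C1 bond (Suzuki–Miyaura), and the alkenyl boronate back to a 1,3-diarylpropyne (syn-hydroboration, benzyl–alkynyl coupling, aldehyde-to-alkyne homologation).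
3. Forward: three aryl building blocks are joined into the open chain in six steps; the cyclopentane is the only ring made (step 7); debenzylation ends the route.
4. Enabling feature: the 4-hydroxyphenyl group on C3 turns the carbinol into a p-quinone methide, whose exocyclic carbon, the C3a=C7a bond of the resorcinol ring and the C1=C2 olefin form a pentadienyl cation; the benzylic CH2 on C1 supplies the ene hydrogen.
5. Stereochemistry: olefin geometry from syn-borylcupration and stereoretentive coupling; C3 from a chiral Brønsted acid bound to the quinone methide; C2 (trans) and the E-benzylidene from conrotatory closure of the E-olefin and ene-type proton loss.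

Key step: step 7

Remark: the sense of induction of the acid in step 7 cannot be derived from precedent; the catalyst is used as the enantiomer that leads to the (2S,3S) series, and the first run shows which one that is.
Remark: compounds 3, 6 and 9 are taken as catalogue compounds.

**Step 1**
Reactants: 1 3,5-bis(benzyloxy)benzaldehyde
Product: 2 1,3-bis(benzyloxy)-5-ethynylbenzene
Conditions: dimethyl (1-diazo-2-oxopropyl)phosphonate, K2CO3, MeOH/THF, 0 °C to rt
Reagents that add atoms: dimethyl (1-diazo-2-oxopropyl)phosphonate (CC(=O)C(=[N+]=[N-])P(=O)(OC)OC)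
Why: Ohira–Bestmann (Seyferth–Gilbert) homologation: the diazomethylphosphonate anion released by methanolysis olefinates the non-enolisable aldehyde and the diazoalkene loses N2 to give the terminal alkyne, with benzyl ethers inert to K2CO3/MeOH.

**Step 2**
Reactants: 2 1,3-bis(benzyloxy)-5-ethynylbenzene; 3 4-benzyloxy-3-methoxybenzyl chloride
Product: 4 1,3-bis(benzyloxy)-5-[3-(4-benzyloxy-3-methoxyphenyl)prop-1-yn-1-yl]benzene
Conditions: PdCl2(MeCN)2 (2 mol%), XPhos (6 mol%), Cs2CO3, THF, 65 °C
Reagents that add atoms: none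
Why: copper-free Heck-type alkynylation: oxidative addition of the electron-rich benzyl chloride to zerovalent palladium, carbonate-assisted alkynyl transfer and reductive elimination should give the 1,3-diarylpropyne, the mild base keeping propargyl-to-allene isomerisation slow.

**Step 3**
Reactants: 4 the 1,3-diarylpropyne
Product: 5 (Z)-alkenyl pinacol boronate (boron on the benzyl-bearing carbon, boron and olefinic H cis)
Conditions: CuCl (5 mol%), Xantphos (5 mol%), NaOt-Bu (10 mol%), B2pin2, MeOH (2 equiv), THF, rt
Reagents that add atoms: bis(pinacolato)diboron (CC1(C)OB(OC1(C)C)B1OC(C)(C)C(C)(C)O1)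
Why: copper-catalysed formal hydroboration: syn-borylcupration puts copper next to the aryl ring and boron on the benzyl-bearing carbon, and methanol protonates the C–Cu bond with retention, which fixes the olefin geometry.

**Step 4**
Reactants: 6 1,3-bis(benzyloxy)-5-bromobenzene
Product: 7 2,4-bis(benzyloxy)-6-bromobenzaldehyde
Conditions: POCl3, DMF, 0 to 80 °C; then aq. NaOAc
Reagents that add atoms: N,N-dimethylformamide (CN(C)C=O); water (O)
Why: Vilsmeier–Haack formylation: the chloroiminium ion should attack the position ortho to bromine, which is para to one benzyloxy group, ortho to the other and less hindered than the position flanked by both ethers.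

**Step 5**
Reactants: 5 the (Z)-alkenyl boronate; 7 2,4-bis(benzyloxy)-6-bromobenzaldehyde
Product: 8 2,4-bis(benzyloxy)-6-[(E)-1-[3,5-bis(benzyloxy)phenyl]-3-(4-benzyloxy-3-methoxyphenyl)prop-1-en-2-yl]benzaldehyde
Conditions: Pd(OAc)2 (5 mol%), SPhos (10 mol%), K3PO4, toluene/H2O, 80 °C
Reagents that add atoms: none
Why: Suzuki–Miyaura coupling: oxidative addition into the C–Br bond activated by the ortho formyl group, then transmetalation and reductive elimination with retention of olefin geometry, so the two aryl groups on the olefin end up trans (E).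

**Step 6**
Reactants: 8 the alkenyl benzaldehyde; 9 (4-bromo-2-methoxyphenoxy)(tert-butyl)dimethylsilane
Product: 12 racemic p-hydroxybenzhydrol, via aryllithium 10 (not isolated), via lithium alkoxide silyl ether 11 (not isolated)
Conditions: n-BuLi, THF, −78 °C (on 9); then 8, −78 to 0 °C; then TBAF, 0 °C; aq. pH 7 buffer
Reagents that add atoms: none
Why: bromine–lithium exchange, 1,2-addition of the aryllithium to the non-enolisable aldehyde and fluoride cleavage of the aryl silyl ether in the same flask; the carbinol centre is formed racemic, which is of no consequence because it is planarised in step 7.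

**Step 7**
Reactants: 12 racemic p-hydroxybenzhydrol
Product: 15 (2S,3S)-penta-O-benzylgnetulin, via p-quinone methide 13 (not isolated), via indanyl cation 14 (not isolated)
Conditions: 3,3′-bis(2,4,6-triisopropylphenyl)-1,1′-binaphthyl-2,2′-diyl N-triflylphosphoramide (5 mol%, the enantiomer that gives (2S,3S)-15), 5 Å MS, toluene (0.01 M), −40 to −20 °C
Reagents that add atoms: none
Why: Proposed new method: the acid dehydrates 12 to the ion-paired p-quinone methide 13, whose exocyclic carbon, the C3a=C7a bond of the resorcinol ring and the E-olefin form a pentadienyl cation that closes the five-membered ring by conrotatory 4π cyclisation (5-exo-trig at the quinone methide carbon, 5-endo-trig at the olefin) to cation 14, which loses a proton from the exocyclic benzylic CH2 to the catalyst anion, so that overall an intramolecular quinone-methide ene reaction of type 2 takes place and the acid is regenerated. The closest known reaction types are the Brønsted-acid-mediated cation–olefin cyclisation of 2-styryl diarylcarbinols to 1,2-diarylindanes and the chiral-phosphoric-acid-catalysed enantioselective 1,6-addition to p-quinone methides formed in situ from p-hydroxybenzyl alcohols; their merger with an unactivated olefin donor and ene termination is without direct precedent. C3 is controlled by the catalyst, which stays hydrogen-bonded to the quinone methide oxygen and should let the olefin reach only one face of the exocyclic carbon (one sense of conrotation). C2 is controlled by the E-olefin geometry: with both aryl groups on the outside of the U-shaped cation, conrotation can only give the 2,3-trans indane. The step needs ring closure through the olefin carbon that carries the bis(benzyloxy)phenyl group (the other carbon could only form a four-membered ring), loss of the exocyclic and not of the C2 proton, and E geometry of the new olefin. Exocyclic proton loss should be favoured because that C–H is activated by the p-benzyloxyaryl group (the developing styrene is conjugated with this donor) while C2–H is shielded by three aryl groups and its loss would build a strained tetrasubstituted indene, and the E isomer because the Z isomer would force the aryl group against C7–H; low temperature and the weakly basic counter-anion should keep the outcome kinetic.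

**Step 8**
Reactants: 15 (2S,3S)-penta-O-benzylgnetulin
Product: 16 gnetulin
Conditions: BCl3, C6HMe5, CH2Cl2, −78 °C; then MeOH
Reagents that add atoms: none
Why: Lewis-acid debenzylation with a cation scavenger: BCl3 ionises the five benzyl ethers at −78 °C and pentamethylbenzene traps the benzyl cations before they alkylate the electron-rich rings or the stilbene, while aryl methyl ethers and the two stereocentres should stay untouched, a reaction type established for benzyl-protected stilbene dimers with exocyclic benzylidene groups.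

**Compound list**
1 | 3,5-bis(benzyloxy)benzaldehyde | O=Cc1cc(OCc2ccccc2)cc(OCc2ccccc2)c1 | starting material
2 | 1,3-bis(benzyloxy)-5-ethynylbenzene | C#Cc1cc(OCc2ccccc2)cc(OCc2ccccc2)c1 | intermediate
3 | 1-(benzyloxy)-4-(chloromethyl)-2-methoxybenzene (4-benzyloxy-3-methoxybenzyl chloride) | COc1cc(CCl)ccc1OCc1ccccc1 | starting material
4 | 1,3-bis(benzyloxy)-5-[3-(4-benzyloxy-3-methoxyphenyl)prop-1-yn-1-yl]benzene | COc1cc(CC#Cc2cc(OCc3ccccc3)cc(OCc3ccccc3)c2)ccc1OCc1ccccc1 | intermediate
5 | 2-[(Z)-1-[3,5-bis(benzyloxy)phenyl]-3-(4-benzyloxy-3-methoxyphenyl)prop-1-en-2-yl]-4,4,5,5-tetramethyl-1,3,2-dioxaborolane | COc1cc(C/C(B2OC(C)(C)C(C)(C)O2)=C\c2cc(OCc3ccccc3)cc(OCc3ccccc3)c2)ccc1OCc1ccccc1 | intermediate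
6 | 1,3-bis(benzyloxy)-5-bromobenzene | Brc1cc(OCc2ccccc2)cc(OCc2ccccc2)c1 | starting material
7 | 2,4-bis(benzyloxy)-6-bromobenzaldehyde | O=Cc1c(Br)cc(OCc2ccccc2)cc1OCc1ccccc1 | intermediate
8 | 2,4-bis(benzyloxy)-6-[(E)-1-[3,5-bis(benzyloxy)phenyl]-3-(4-benzyloxy-3-methoxyphenyl)prop-1-en-2-yl]benzaldehyde | O=Cc1c(OCc2ccccc2)cc(OCc2ccccc2)cc1/C(Cc1ccc(OCc2ccccc2)c(OC)c1)=C/c1cc(OCc2ccccc2)cc(OCc2ccccc2)c1 | intermediate
9 | (4-bromo-2-methoxyphenoxy)(tert-butyl)dimethylsilane | COc1cc(Br)ccc1O[Si](C)(C)C(C)(C)C | starting material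
10 | [4-(tert-butyldimethylsilyloxy)-3-methoxyphenyl]lithium | COc1cc([Li])ccc1O[Si](C)(C)C(C)(C)C | intermediate
11 | lithium alkoxide of the racemic O-silyl benzhydrol formed from 8 and 10 | [Li+].[O-]C(c1ccc(O[Si](C)(C)C(C)(C)C)c(OC)c1)c1c(OCc2ccccc2)cc(OCc2ccccc2)cc1/C(Cc1ccc(OCc2ccccc2)c(OC)c1)=C/c1cc(OCc2ccccc2)cc(OCc2ccccc2)c1 | intermediate
12 | racemic 4-[{2,4-bis(benzyloxy)-6-[(E)-1-[3,5-bis(benzyloxy)phenyl]-3-(4-benzyloxy-3-methoxyphenyl)prop-1-en-2-yl]phenyl}(hydroxy)methyl]-2-methoxyphenol | OC(c1ccc(O)c(OC)c1)c1c(OCc2ccccc2)cc(OCc2ccccc2)cc1/C(Cc1ccc(OCc2ccccc2)c(OC)c1)=C/c1cc(OCc2ccccc2)cc(OCc2ccccc2)c1 | intermediate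
13 | p-quinone methide: 4-[{2,4-bis(benzyloxy)-6-[(E)-alkenyl]phenyl}methylidene]-2-methoxycyclohexa-2,5-dien-1-one (alkenyl as in 12) | COC1=CC(=Cc2c(OCc3ccccc3)cc(OCc3ccccc3)cc2/C(Cc2ccc(OCc3ccccc3)c(OC)c2)=C/c2cc(OCc3ccccc3)cc(OCc3ccccc3)c2)C=CC1=O | intermediate
14 | ring-closed tertiary benzylic indan-1-ylium cation (2,3-trans, C2 and C3 configured as in 15), ion-paired with the catalyst anion | COc1cc(C[C+]2c3cc(OCc4ccccc4)cc(OCc4ccccc4)c3[C@H](c3ccc(O)c(OC)c3)[C@H]2c2cc(OCc3ccccc3)cc(OCc3ccccc3)c2)ccc1OCc1ccccc1 | intermediate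
15 | (2S,3S)-penta-O-benzylgnetulin: 4-[(1S,2S,3E)-5,7-bis(benzyloxy)-3-(4-benzyloxy-3-methoxybenzylidene)-2-[3,5-bis(benzyloxy)phenyl]-2,3-dihydro-1H-inden-1-yl]-2-methoxyphenol | COc1cc(/C=C2/c3cc(OCc4ccccc4)cc(OCc4ccccc4)c3[C@H](c3ccc(O)c(OC)c3)[C@H]2c2cc(OCc3ccccc3)cc(OCc3ccccc3)c2)ccc1OCc1ccccc1 | intermediate
16 | gnetulin: (1E,2S,3S)-2-(3,5-dihydroxyphenyl)-3-(4-hydroxy-3-methoxyphenyl)-1-[(4-hydroxy-3-methoxyphenyl)methylidene]-2,3-dihydro-1H-indene-4,6-diol | COc1cc(/C=C2/c3cc(O)cc(O)c3[C@H](c3ccc(O)c(OC)c3)[C@H]2c2cc(O)cc(O)c2)ccc1O | target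

**Totals**
Total step count: 8. Longest linear sequence: 7 steps (steps 1, 2, 3, 5, 6, 7, 8).

**Steps most likely to fail**

Step 7 (new method). What may go wrong: proton loss from the ring methine C2–H or acid-promoted olefin migration (endocyclic indene), and weak facial discrimination by the catalyst. The fallback uses known chemistry, sets out from alkyne 2 and bromoaldehyde 7 and comes back at target 16. Hydroboration of 2 with pinacolborane (Cp2Zr(H)Cl cat.) gives the (E)-styrylboronate F1. Suzuki–Miyaura coupling with 7 under the conditions of step 5 gives the (E)-stilbene aldehyde F2. Addition of the aryl Grignard reagent F3 (from 1-(benzyloxy)-4-bromo-2-methoxybenzene and Mg) gives the hexabenzyl benzhydrol F4. CF3CO2H in CH2Cl2 at low temperature ionises F4, the stilbene closes the same C2–C3 bond (2,3-trans), and the secondary indanyl cation is captured by the benzylic thiol F5 (from chloride 3 and NaSH) to give the sulfide F6. mCPBA gives the sulfone F7. A Ramberg–Bäcklund reaction (KOH, CCl4, t-BuOH/H2O) places the double bond unambiguously between C1 and the benzylic carbon and gives racemic hexa-O-benzylgnetulin F8. Preparative HPLC on a chiral stationary phase gives (2S,3S)-hexa-O-benzylgnetulin F9, which is debenzylated under the conditions of step 8 to 16.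

Step 3. What may go wrong: base-promoted isomerisation of the propargylic CH2 (allene formation) and borylcupration with reversed regiochemistry. The fallback sets out from 4 and 7, comes back at 8 and bypasses 5. It is a palladium-catalysed syn-hydroarylation (Pd(OAc)2, PPh3, HCO2Na, DMF, 60 °C): oxidative addition of 7, carbopalladation of 4 with the aryl group going to the benzyl-bearing alkyne carbon, and reduction of the vinylpalladium by formate should give 8 directly. No new compound arises (entry F0).

Step 2. What may go wrong: propargyl-to-allene isomerisation of the product under carbonate and alkyne homocoupling. The fallback sets out from 2 and comes back at 4. Deprotonation of 2 with n-BuLi gives the lithium acetylide F10, which adds to 4-(benzyloxy)-3-methoxybenzaldehyde to give the propargylic alcohol F11. Ionic deoxygenation (Et3SiH, BF3·OEt2, CH2Cl2, −78 to 0 °C) through the aryl-stabilised propargylic cation should give 4.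

**Further compounds**
F1 | step 7 | (E)-2-[2-[3,5-bis(benzyloxy)phenyl]ethenyl]-4,4,5,5-tetramethyl-1,3,2-dioxaborolane | CC1(C)OB(/C=C/c2cc(OCc3ccccc3)cc(OCc3ccccc3)c2)OC1(C)C
F2 | step 7 | 2,4-bis(benzyloxy)-6-[(E)-2-[3,5-bis(benzyloxy)phenyl]ethenyl]benzaldehyde | O=Cc1c(OCc2ccccc2)cc(OCc2ccccc2)cc1/C=C/c1cc(OCc2ccccc2)cc(OCc2ccccc2)c1
F3 | step 7 | (4-benzyloxy-3-methoxyphenyl)magnesium bromide | COc1cc([Mg]Br)ccc1OCc1ccccc1
F4 | step 7 | racemic {2,4-bis(benzyloxy)-6-[(E)-2-[3,5-bis(benzyloxy)phenyl]ethenyl]phenyl}(4-benzyloxy-3-methoxyphenyl)methanol | OC(c1ccc(OCc2ccccc2)c(OC)c1)c1c(OCc2ccccc2)cc(OCc2ccccc2)cc1/C=C/c1cc(OCc2ccccc2)cc(OCc2ccccc2)c1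
F5 | step 7 | (4-benzyloxy-3-methoxyphenyl)methanethiol | COc1cc(CS)ccc1OCc1ccccc1
F6 | step 7 | racemic 1,2-trans-2,3-trans 4,6-bis(benzyloxy)-1-[(4-benzyloxy-3-methoxybenzyl)sulfanyl]-2-[3,5-bis(benzyloxy)phenyl]-3-(4-benzyloxy-3-methoxyphenyl)indane | COc1cc(CSC2c3cc(OCc4ccccc4)cc(OCc4ccccc4)c3C(c3ccc(OCc4ccccc4)c(OC)c3)C2c2cc(OCc3ccccc3)cc(OCc3ccccc3)c2)ccc1OCc1ccccc1
F7 | step 7 | the corresponding racemic sulfone | COc1cc(CS(=O)(=O)C2c3cc(OCc4ccccc4)cc(OCc4ccccc4)c3C(c3ccc(OCc4ccccc4)c(OC)c3)C2c2cc(OCc3ccccc3)cc(OCc3ccccc3)c2)ccc1OCc1ccccc1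
F8 | step 7 | racemic 2,3-trans hexa-O-benzylgnetulin | COc1cc(/C=C2/c3cc(OCc4ccccc4)cc(OCc4ccccc4)c3C(c3ccc(OCc4ccccc4)c(OC)c3)C2c2cc(OCc3ccccc3)cc(OCc3ccccc3)c2)ccc1OCc1ccccc1
F9 | step 7 | (2S,3S)-hexa-O-benzylgnetulin | COc1cc(/C=C2/c3cc(OCc4ccccc4)cc(OCc4ccccc4)c3[C@H](c3ccc(OCc4ccccc4)c(OC)c3)[C@H]2c2cc(OCc3ccccc3)cc(OCc3ccccc3)c2)ccc1OCc1ccccc1
F0 | step 3 | none | none
F10 | step 2 | lithium [3,5-bis(benzyloxy)phenyl]acetylide | [Li]C#Cc1cc(OCc2ccccc2)cc(OCc2ccccc2)c1
F11 | step 2 | racemic 3-[3,5-bis(benzyloxy)phenyl]-1-(4-benzyloxy-3-methoxyphenyl)prop-2-yn-1-ol | OC(C#Cc1cc(OCc2ccccc2)cc(OCc2ccccc2)c1)c1ccc(OCc2ccccc2)c(OC)c1
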